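## Retrosynthetic overview

1. The dihydrofuran ring is the only ring made and is closed last: the O1–C2 bond forms by acid-mediated cyclisation of an ortho-hydroxyaryl benzylic carbinol, and C3 steers C2 to trans.
2. The C2–aryl bond comes from aldehyde-selective addition of a protected syringyl-titanium reagent to an α-aryl aldehyde held as its lactol.
3. The aldehyde comes from ozonolysis of an E-propenyl group; the C3a–C3 bond and the C3 stereocentre come from an aromatic Claisen [3,3]-rearrangement with 1,3-chirality transfer (key step).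
4. The Claisen substrate comes from acetovanillone by Mitsunobu inversion of an (R)-allylic alcohol, made by cross-metathesis of (R)-but-3-en-2-ol, the single source of chirality.
5. Both benzene rings are bought (acetovanillone and 4-bromo-2,6-dimethoxyphenol).

Assumption: the target is read as the (2S,3R)-trans isomer, and enantiopure (R)-but-3-en-2-ol is taken as a purchasable bulk chiral building block.

Abbreviations: TBS = tert-butyldimethylsilyl; MOM = methoxymethyl.

## Route

**Step 1**
Reactants: 1 (R)-but-3-en-2-ol; 2 allyloxy(tert-butyl)dimethylsilane (3 equiv)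
Product: 3 (2R,3E)-5-[(tert-butyldimethylsilyl)oxy]pent-3-en-2-ol
Conditions: second-generation Hoveyda–Grubbs catalyst RuCl2(H2IMes)(=CH-C6H4-2-OiPr) (3 mol %), CH2Cl2, 40 °C; E isomer isolated by chromatography
Reagents that add atoms: none
Why: Olefin cross-metathesis of a secondary allylic alcohol with excess allyl silyl ether is driven by ethene loss and is E-selective, and the carbinol stereocentre of 1 is not touched.

**Step 2**
Reactants: 3 (2R,3E)-5-[(tert-butyldimethylsilyl)oxy]pent-3-en-2-ol; 4 acetovanillone, 1-(4-hydroxy-3-methoxyphenyl)ethan-1-one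
Product: 5 1-[4-({(2S,3E)-5-[(tert-butyldimethylsilyl)oxy]pent-3-en-2-yl}oxy)-3-methoxyphenyl]ethan-1-one
Conditions: PPh3, DIAD, THF, 0 °C → rt
Reagents that add atoms: none
Why: Mitsunobu etherification, in which the acidic phenol (pKa about 8) displaces the alkoxyphosphonium leaving group by SN2 with inversion, turning the R carbinol into the S aryl ether.

**Step 3**
Reactants: 5 the (S,E)-aryl allyl ether
Product: 6 1-(3-{(2R,3E)-1-[(tert-butyldimethylsilyl)oxy]pent-3-en-2-yl}-4-hydroxy-5-methoxyphenyl)ethan-1-one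
Conditions: PhNEt2, 185 °C, sealed tube, 6 h
Reagents that add atoms: none
Why: Aromatic Claisen rearrangement, a [3,3]-sigmatropic shift through a chair transition state with the methyl group pseudo-equatorial, forms the C3a–C3 bond suprafacially at the only free ortho position, so the S C–O stereocentre is relayed into the R benzylic stereocentre and a new E-propenyl group.

**Step 4**
Reactants: 6 the (R,E)-ortho-pentenyl phenol
Product: 9 1-[(3R)-3-({[tert-butyldimethylsilyl]oxy}methyl)-2-hydroxy-7-methoxy-2,3-dihydro-1-benzofuran-5-yl]ethan-1-one (lactol; C2 epimers), via secondary ozonide 7 (not isolated), via hydroxy aldehyde 8 (not isolated)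
Conditions: O3, CH2Cl2, −78 °C; then PPh3, −78 °C → rt; quick filtration through Et3N-deactivated SiO2, used at once
Reagents that add atoms: ozone, [O-][O+]=O
Why: Ozonolysis with reductive work-up cleaves the electron-rich disubstituted alkene much faster than the acetyl-deactivated phenol reacts, and the aldehyde closes onto the phenol to a lactol that masks the epimerisable α-aryl aldehyde without breaking any bond to the stereocentre.

**Step 5**
Reactants: 10 4-bromo-2,6-dimethoxyphenol
Product: 11 5-bromo-1,3-dimethoxy-2-(methoxymethoxy)benzene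
Conditions: MOMCl, K2CO3, acetone, 0 °C → rt
Reagents that add atoms: chloromethyl methyl ether (MOMCl), COCCl
Why: Williamson-type O-alkylation of the phenoxide gives an acetal protecting group that survives organolithium chemistry and falls off in the final acid step.

**Step 6**
Reactants: 9 the (3R)-lactol; 11 5-bromo-1,3-dimethoxy-2-(methoxymethoxy)benzene (3 equiv)
Product: 14 1-[3-{(2R)-3-[(tert-butyldimethylsilyl)oxy]-1-[3,5-dimethoxy-4-(methoxymethoxy)phenyl]-1-hydroxypropan-2-yl}-4-hydroxy-5-methoxyphenyl]ethan-1-one (both C1 epimers), via aryllithium 12 (not isolated), via aryltitanium triisopropoxide 13 (not isolated)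
Conditions: 11, n-BuLi, THF, −78 °C; ClTi(OiPr)3, −78 → −40 °C; then 9, −40 → 0 °C; aq. NH4Cl
Reagents that add atoms: none
Why: Bromine–lithium exchange and transmetalation give a weakly basic aryltitanium triisopropoxide whose carbonyl addition is aldehyde-selective, so it adds to the ring-opened lactol and spares the aryl methyl ketone without epimerising or β-eliminating the α-aryl-β-silyloxy aldehyde; one equivalent is consumed by the lactol hydroxyl, and the new carbinol configuration is irrelevant.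

**Step 7**
Reactants: 14 the diol (both C1 epimers)
Product: 16 1-[(2S,3R)-2-(4-hydroxy-3,5-dimethoxyphenyl)-3-(hydroxymethyl)-7-methoxy-2,3-dihydro-1-benzofuran-5-yl]ethan-1-one, via cyclised MOM ether 15 (not isolated)
Conditions: 3 M aq. HCl/THF (1:3), rt → 45 °C
Reagents that add atoms: none
Why: Acid-mediated SN1 cyclodehydration, in which the ring A phenol captures the trioxygenated benzylic cation (5-membered ring closure), funnels both carbinol epimers into the thermodynamically favoured 2,3-trans ring so that C3 (R) sets C2 (S), while the same acid cleaves the TBS ether and the MOM acetal.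

## Compound list

1 | (R)-but-3-en-2-ol | C[C@@H](O)C=C | starting material
2 | allyloxy(tert-butyl)dimethylsilane | C=CCO[Si](C)(C)C(C)(C)C | starting material
3 | (2R,3E)-5-[(tert-butyldimethylsilyl)oxy]pent-3-en-2-ol | C[C@@H](O)/C=C/CO[Si](C)(C)C(C)(C)C | intermediate
4 | acetovanillone, 1-(4-hydroxy-3-methoxyphenyl)ethan-1-one | CC(=O)c1ccc(O)c(OC)c1 | starting material
5 | 1-[4-({(2S,3E)-5-[(tert-butyldimethylsilyl)oxy]pent-3-en-2-yl}oxy)-3-methoxyphenyl]ethan-1-one | C[C@H](Oc1ccc(C(C)=O)cc1OC)/C=C/CO[Si](C)(C)C(C)(C)C | intermediate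
6 | 1-(3-{(2R,3E)-1-[(tert-butyldimethylsilyl)oxy]pent-3-en-2-yl}-4-hydroxy-5-methoxyphenyl)ethan-1-one | CC(=O)c1cc(OC)c(O)c([C@H](CO[Si](C)(C)C(C)(C)C)/C=C/C)c1 | intermediate
7 | secondary ozonide of 6, 1-(3-{(1R)-2-[(tert-butyldimethylsilyl)oxy]-1-(5-methyl-1,2,4-trioxolan-3-yl)ethyl}-4-hydroxy-5-methoxyphenyl)ethan-1-one (trioxolane centres mixed) | CC(=O)c1cc(OC)c(O)c([C@H](CO[Si](C)(C)C(C)(C)C)C2OOC(C)O2)c1 | intermediate
8 | (2R)-2-(5-acetyl-2-hydroxy-3-methoxyphenyl)-3-[(tert-butyldimethylsilyl)oxy]propanal | CC(=O)c1cc(OC)c(O)c([C@H](CO[Si](C)(C)C(C)(C)C)C=O)c1 | intermediate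
9 | 1-[(3R)-3-({[tert-butyldimethylsilyl]oxy}methyl)-2-hydroxy-7-methoxy-2,3-dihydro-1-benzofuran-5-yl]ethan-1-one (C2 epimers) | COc1cc(C(C)=O)cc2c1OC(O)[C@H]2CO[Si](C)(C)C(C)(C)C | intermediate
10 | 4-bromo-2,6-dimethoxyphenol | COc1cc(Br)cc(OC)c1O | starting material
11 | 5-bromo-1,3-dimethoxy-2-(methoxymethoxy)benzene | COCOc1c(OC)cc(Br)cc1OC | intermediate
12 | [3,5-dimethoxy-4-(methoxymethoxy)phenyl]lithium | [Li]c1cc(OC)c(OCOC)c(OC)c1 | intermediate
13 | [3,5-dimethoxy-4-(methoxymethoxy)phenyl]titanium triisopropoxide | CC(C)O[Ti](OC(C)C)(OC(C)C)c1cc(OC)c(OCOC)c(OC)c1 | intermediate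
14 | 1-[3-{(2R)-3-[(tert-butyldimethylsilyl)oxy]-1-[3,5-dimethoxy-4-(methoxymethoxy)phenyl]-1-hydroxypropan-2-yl}-4-hydroxy-5-methoxyphenyl]ethan-1-one (both C1 epimers) | CC(=O)c1cc(OC)c(O)c([C@H](CO[Si](C)(C)C(C)(C)C)C(O)c2cc(OC)c(OCOC)c(OC)c2)c1 | intermediate
15 | 1-[(2S,3R)-2-[3,5-dimethoxy-4-(methoxymethoxy)phenyl]-3-(hydroxymethyl)-7-methoxy-2,3-dihydro-1-benzofuran-5-yl]ethan-1-one | COCOc1c(OC)cc([C@H]2Oc3c(OC)cc(C(C)=O)cc3[C@@H]2CO)cc1OC | intermediate
16 | 1-[(2S,3R)-2-(4-hydroxy-3,5-dimethoxyphenyl)-3-(hydroxymethyl)-7-methoxy-2,3-dihydro-1-benzofuran-5-yl]ethan-1-one | COc1cc([C@H]2Oc3c(OC)cc(C(C)=O)cc3[C@@H]2CO)cc(OC)c1O | target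

## Step count and risk

Total steps: 7. Longest linear sequence: 6 (steps 1, 2, 3, 4, 6, 7); step 5 is a one-step side branch.

The three steps most likely to fail are steps 2, 3 and 6, with step 6 the riskiest.

Step 2 (Mitsunobu) may give some SN2′ ether or partial loss of configuration at the allylic carbinol. The fallback sets out from 2, which is cross-metathesised under the step 1 conditions with purchased (S)-but-3-en-2-ol to give (2S,3E)-5-[(tert-butyldimethylsilyl)oxy]pent-3-en-2-ol F1. F1 is deprotonated in situ with KN(SiMe3)2 in THF/DMF at 0 °C and displaces fluoride from purchased 1-(4-fluoro-3-methoxyphenyl)ethan-1-one by nucleophilic aromatic substitution para to the acetyl group. The C–O bond of F1 is never broken, so the S configuration is retained and the fallback comes back to the route at 5.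

Step 3 (Claisen) may suffer from incomplete chirality transfer through the minor axial-methyl pathway, from abnormal Claisen isomerisation of the hot free phenol, or from ether cleavage. The fallback sets out from 5 and runs the rearrangement in PhNEt2/Ac2O with NaOAc at 180 °C, so that phenol 6 is acetylated as it forms and is isolated as 4-acetyl-2-methoxy-6-{(2R,3E)-1-[(tert-butyldimethylsilyl)oxy]pent-3-en-2-yl}phenyl acetate F2, which can no longer isomerise. Methanolysis of F2 (K2CO3, MeOH, rt) leaves the TBS ether intact and comes back to the route at 6.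

Step 6 (aldehyde-selective arylation) may fail through competing attack on the ketone, sluggish lactol opening, or epimerisation and β-elimination of the α-aryl-β-silyloxy aldehyde. The fallback sets out from 5 and masks the ketone first:

- Ketalisation with 1,2-bis(trimethylsilyloxy)ethane and catalytic TMSOTf (CH2Cl2, −78 °C) gives 2-[4-({(2S,3E)-5-[(tert-butyldimethylsilyl)oxy]pent-3-en-2-yl}oxy)-3-methoxyphenyl]-2-methyl-1,3-dioxolane F3.
- Claisen rearrangement as in step 3 gives 2-{(2R,3E)-1-[(tert-butyldimethylsilyl)oxy]pent-3-en-2-yl}-6-methoxy-4-(2-methyl-1,3-dioxolan-2-yl)phenol F4.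
- Ozonolysis and PPh3 reduction as in step 4 lead through the secondary ozonide of F4, 2-{(1R)-2-[(tert-butyldimethylsilyl)oxy]-1-(5-methyl-1,2,4-trioxolan-3-yl)ethyl}-6-methoxy-4-(2-methyl-1,3-dioxolan-2-yl)phenol F5, and the open aldehyde (2R)-3-[(tert-butyldimethylsilyl)oxy]-2-[2-hydroxy-3-methoxy-5-(2-methyl-1,3-dioxolan-2-yl)phenyl]propanal F6, to the lactol (3R)-3-({[tert-butyldimethylsilyl]oxy}methyl)-7-methoxy-5-(2-methyl-1,3-dioxolan-2-yl)-2,3-dihydro-1-benzofuran-2-ol F7.
- With the ketone masked, aryllithium 12 itself (3 equiv, THF, −78 °C) adds to F7 to give the diol 2-{(2R)-3-[(tert-butyldimethylsilyl)oxy]-1-[3,5-dimethoxy-4-(methoxymethoxy)phenyl]-1-hydroxypropan-2-yl}-6-methoxy-4-(2-methyl-1,3-dioxolan-2-yl)phenol F8.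
- Under the acid of step 7, F8 first loses its dioxolane, which brings the fallback back to the route at 14 in the flask, and 14 goes on to 16 as in step 7.

## Further compounds

F1 | step 2 | (2S,3E)-5-[(tert-butyldimethylsilyl)oxy]pent-3-en-2-ol | C[C@H](O)/C=C/CO[Si](C)(C)C(C)(C)C
F2 | step 3 | 4-acetyl-2-methoxy-6-{(2R,3E)-1-[(tert-butyldimethylsilyl)oxy]pent-3-en-2-yl}phenyl acetate | CC(=O)Oc1c(OC)cc(C(C)=O)cc1[C@H](CO[Si](C)(C)C(C)(C)C)/C=C/C
F3 | step 6 | 2-[4-({(2S,3E)-5-[(tert-butyldimethylsilyl)oxy]pent-3-en-2-yl}oxy)-3-methoxyphenyl]-2-methyl-1,3-dioxolane | C[C@H](Oc1ccc(C2(C)OCCO2)cc1OC)/C=C/CO[Si](C)(C)C(C)(C)C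
F4 | step 6 | 2-{(2R,3E)-1-[(tert-butyldimethylsilyl)oxy]pent-3-en-2-yl}-6-methoxy-4-(2-methyl-1,3-dioxolan-2-yl)phenol | CC1(OCCO1)c1cc(OC)c(O)c([C@H](CO[Si](C)(C)C(C)(C)C)/C=C/C)c1
F5 | step 6 | 2-{(1R)-2-[(tert-butyldimethylsilyl)oxy]-1-(5-methyl-1,2,4-trioxolan-3-yl)ethyl}-6-methoxy-4-(2-methyl-1,3-dioxolan-2-yl)phenol | CC1(OCCO1)c1cc(OC)c(O)c([C@H](CO[Si](C)(C)C(C)(C)C)C2OOC(C)O2)c1
F6 | step 6 | (2R)-3-[(tert-butyldimethylsilyl)oxy]-2-[2-hydroxy-3-methoxy-5-(2-methyl-1,3-dioxolan-2-yl)phenyl]propanal | CC1(OCCO1)c1cc(OC)c(O)c([C@H](CO[Si](C)(C)C(C)(C)C)C=O)c1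
F7 | step 6 | (3R)-3-({[tert-butyldimethylsilyl]oxy}methyl)-7-methoxy-5-(2-methyl-1,3-dioxolan-2-yl)-2,3-dihydro-1-benzofuran-2-ol | COc1cc(C3(C)OCCO3)cc2c1OC(O)[C@H]2CO[Si](C)(C)C(C)(C)C
F8 | step 6 | 2-{(2R)-3-[(tert-butyldimethylsilyl)oxy]-1-[3,5-dimethoxy-4-(methoxymethoxy)phenyl]-1-hydroxypropan-2-yl}-6-methoxy-4-(2-methyl-1,3-dioxolan-2-yl)phenol | CC1(OCCO1)c1cc(OC)c(O)c([C@H](CO[Si](C)(C)C(C)(C)C)C(O)c2cc(OC)c(OCOC)c(OC)c2)c1
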